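**Plan**

- Retrosynthesis: the C8–CH2 bond of the prenyl group is traced back to a 5-O-prenyl ether. Ring C is then cut at O1–C8a and C4–C4a, C2 is cut from C3 as a formate carbon, and the pyran on ring B is cut at O–CMe2 and at its aryl–CH= bond.
- Enabling feature: on ring A, O1 (on C8a) and the C4 carbonyl (on C4a) are ortho neighbours, and O5 sits on the carbon next to C4a. A 3-alkoxyaryne gives exactly this pattern when it takes an oxygen nucleophile at its far carbon and an acyl group at the carbon beside the alkoxy group.
- Forward order: rings A and B are bought as phloroglucinol and 2,4-dihydroxyphenylacetic acid. The pyran (ring D) is closed first on ring B by a propargyl Claisen cascade, formylation adds C2, and ring C is closed last by the aryne annulation that joins the two halves.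
- Endgame: O5 is unmasked and prenylated, the prenyl group is moved to C8 by a Claisen–Cope sequence, and the last MOM groups are removed.
- Stereochemistry: the target has no stereocentre. The only geometric demands are the ring-fixed cis alkene of ring D and the Z geometry (oxygen cis to ester) of the hydroxyacrylate, which comes from its chelated enol(ate).

Key step: step 11

Remark: isoflavone numbering is used for rings A and C (O1, C2, C3, C4, C4a, C5–C8, C8a) and primes for ring B. MOM = CH2OCH3.

**Route**

Step 1
Reactants: 1 phloroglucinol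
Product: 2 3,5-bis(methoxymethoxy)phenol
Conditions: MOMCl (2 equiv), DIPEA, DMF, 0 °C → rt
Reagents that add atoms: chloromethyl methyl ether, COCCl
Why: Base-mediated O-alkylation of three equivalent phenols, so two equivalents of MOMCl should make the bis-ether the main product, which chromatography frees from under- and over-protected material.

Step 2
Reactants: 2 3,5-bis(methoxymethoxy)phenol
Product: 3 2-bromo-3,5-bis(methoxymethoxy)phenol
Conditions: NBS (1 equiv), CH2Cl2, −78 °C → 0 °C
Reagents that add atoms: N-bromosuccinimide, O=C1CCC(=O)N1Br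
Why: Electrophilic aromatic bromination in which the free hydroxyl is the strongest activator and the site between OH and OMOM is less shielded than the one between two OMOM groups, while one equivalent of NBS at low temperature should stop at the monobromide and releases no acid that could harm the acetals.

Step 3
Reactants: 3 2-bromo-3,5-bis(methoxymethoxy)phenol
Product: 4 [2-bromo-3,5-bis(methoxymethoxy)phenoxy]trimethylsilane
Conditions: HMDS, THF, 65 °C; evaporation
Reagents that add atoms: hexamethyldisilazane, C[Si](C)(C)N[Si](C)(C)C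
Why: Silylation of a phenol with HMDS needs no added base and leaves only a volatile co-product, so the moisture-sensitive silyl ether can be used after simple evaporation.

Step 4
Reactants: 4 [2-bromo-3,5-bis(methoxymethoxy)phenoxy]trimethylsilane
Product: 6 3,5-bis(methoxymethoxy)-2-(trimethylsilyl)phenyl trifluoromethanesulfonate, via lithium silylphenolate 5 (not isolated)
Conditions: n-BuLi, THF, −78 °C; then Tf2O, −78 °C → 0 °C
Reagents that add atoms: trifluoromethanesulfonic anhydride, O=S(=O)(OS(=O)(=O)C(F)(F)F)C(F)(F)F; n-butyllithium, [Li]CCCC (lithium of 5 only)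
Why: Bromine–lithium exchange outruns MOM-directed deprotonation at −78 °C, a 1,3 O→C silyl shift (retro-Brook rearrangement) then gives phenolate 5, and this is sulfonylated in the same flask, which is the standard entry to o-silylaryl triflates.

Step 5
Reactants: 7 2,4-dihydroxyphenylacetic acid
Product: 8 6-hydroxybenzofuran-2(3H)-one
Conditions: p-TsOH·H2O (cat.), toluene, reflux, azeotropic removal of water
Reagents that add atoms: none
Why: Acid-catalysed lactonisation can engage only the ortho hydroxyl in a five-membered ring, which masks O2 and the acid together and leaves the para hydroxyl as the only free phenol.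

Step 6
Reactants: 8 6-hydroxybenzofuran-2(3H)-one
Product: 9 6-(methoxymethoxy)benzofuran-2(3H)-one
Conditions: MOMCl, DIPEA, CH2Cl2, 0 °C → rt
Reagents that add atoms: chloromethyl methyl ether, COCCl
Why: Standard MOM protection of a phenol with an amine base too weak to enolise the lactone appreciably, the MOM ether being chosen because it withstands NaH, CsF and 140 °C later on.

Step 7
Reactants: 9 6-(methoxymethoxy)benzofuran-2(3H)-one
Product: 10 methyl 2-[2-hydroxy-4-(methoxymethoxy)phenyl]acetate
Conditions: NaOMe (cat.), MeOH, 0 °C → rt; AcOH quench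
Reagents that add atoms: methanol, CO
Why: Transesterification in which methoxide opens the strained aryl ester because phenoxide is the better leaving group, which unmasks O2 as the only free phenol and supplies the methyl ester that later serves as the acylating group.

Step 8
Reactants: 10 methyl 2-[2-hydroxy-4-(methoxymethoxy)phenyl]acetate; 11 3-chloro-3-methylbut-1-yne
Product: 12 methyl 2-[4-(methoxymethoxy)-2-(2-methylbut-3-yn-2-yloxy)phenyl]acetate
Conditions: DBU, CuCl2·2H2O (1 mol %), MeCN, 0 °C
Reagents that add atoms: none
Why: Copper-catalysed propargylic substitution of a tertiary propargyl chloride by a phenol is a mild standard route to aryl 1,1-dimethylpropargyl ethers and avoids the heating at which the hydroxy ester could re-lactonise.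

Step 9
Reactants: 12 methyl 2-[4-(methoxymethoxy)-2-(2-methylbut-3-yn-2-yloxy)phenyl]acetate
Product: 14 methyl 2-[5-(methoxymethoxy)-2,2-dimethyl-2H-chromen-8-yl]acetate, via allenylphenol 13 (not isolated)
Conditions: xylenes, 140 °C
Reagents that add atoms: none
Why: The aromatic propargyl Claisen rearrangement can reach only C3 because the other ortho carbon carries the acetate chain, giving allenylphenol 13, and a 1,5-hydrogen shift followed by oxa-6π electrocyclisation closes ring D on O2.

Step 10
Reactants: 14 methyl 2-[5-(methoxymethoxy)-2,2-dimethyl-2H-chromen-8-yl]acetate; 15 methyl formate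
Product: 16 methyl (Z)-3-hydroxy-2-[5-(methoxymethoxy)-2,2-dimethyl-2H-chromen-8-yl]acrylate
Conditions: NaH, THF, 0 °C → rt; AcOH quench at 0 °C
Reagents that add atoms: none
Why: Crossed Claisen condensation with a non-enolisable formate is driven by deprotonation of the product, and mild acidification should give the enol in its hydrogen-bonded Z form with OH and ester cis.

Step 11
Reactants: 6 3,5-bis(methoxymethoxy)-2-(trimethylsilyl)phenyl trifluoromethanesulfonate; 16 methyl (Z)-3-hydroxy-2-[5-(methoxymethoxy)-2,2-dimethyl-2H-chromen-8-yl]acrylate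
Product: 19 5,7-bis(methoxymethoxy)-3-[5-(methoxymethoxy)-2,2-dimethyl-2H-chromen-8-yl]-4H-chromen-4-one, via benzyne 17 (not isolated), via aryl caesium species 18 (not isolated)
Conditions: CsF (4 equiv), THF, 65 °C; 16 stirred with CsF first, then 6 (1.3 equiv) added slowly
Reagents that add atoms: caesium fluoride, [F-].[Cs+] (caesium of 18 only)
Why: Proposed new method: fluoride removes the silyl group of 6 and triflate departs to give aryne 17, the caesium enolate of 16 adds through its oxygen to the aryne carbon remote from the flanking OMOM group (future C8a), and the aryl anion 18 so formed at future C4a attacks the cis-disposed ester and expels methoxide. The closest known reaction type is the fluoride-triggered annulation of arynes with methyl salicylates to xanthones, where a phenoxide plays the part taken here by an enolate oxygen. Ring C closes by 6-exo-trig acyl substitution, and no stereocentre is formed. Regioselective addition to the unsymmetrical aryne is required and is secured by the OMOM group that becomes O5, whose inductive pull and distortion of the triple bond steer the nucleophile to the far carbon and leave the charge beside oxygen. O- rather than C-arylation is also required and should be favoured by the fully substituted enolate carbon, which is screened by the twisted ortho-alkoxyaryl group, while the oxygen-cis-to-ester geometry is kept by the contact ion pair in THF, in which caesium bridges both oxygens, so that crown ethers and dipolar solvents are avoided. Stirring 16 with CsF before 6 is added slowly keeps the aryne dilute and the free enol scarce, so that acylation of 18 should outrun its protonation.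

Step 12
Reactants: 19 5,7-bis(methoxymethoxy)-3-[5-(methoxymethoxy)-2,2-dimethyl-2H-chromen-8-yl]-4H-chromen-4-one
Product: 20 5-hydroxy-7-(methoxymethoxy)-3-[5-(methoxymethoxy)-2,2-dimethyl-2H-chromen-8-yl]-4H-chromen-4-one
Conditions: HCl (cat., methanolic), MeOH–CH2Cl2, 0 °C → rt, stopped after loss of one MOM group
Reagents that add atoms: none
Why: Acid-catalysed transacetalisation in which the MOM group peri to the C4 carbonyl is the most labile, since the carbonyl relays the proton to O5 and the freed phenol is held in a hydrogen-bonded chelate, a selectivity well known for MOM ethers next to aryl ketone carbonyls.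

Step 13
Reactants: 20 5-hydroxy-7-(methoxymethoxy)-3-[5-(methoxymethoxy)-2,2-dimethyl-2H-chromen-8-yl]-4H-chromen-4-one; 21 prenyl bromide
Product: 22 7-(methoxymethoxy)-3-[5-(methoxymethoxy)-2,2-dimethyl-2H-chromen-8-yl]-5-(3-methylbut-2-en-1-yloxy)-4H-chromen-4-one
Conditions: K2CO3, DMF, 40 °C
Reagents that add atoms: none
Why: Williamson etherification of the only free phenol, the chelated 5-OH being sluggish but known to be prenylated on oxygen with K2CO3 in a dipolar solvent and excess bromide.

Step 14
Reactants: 22 7-(methoxymethoxy)-3-[5-(methoxymethoxy)-2,2-dimethyl-2H-chromen-8-yl]-5-(3-methylbut-2-en-1-yloxy)-4H-chromen-4-one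
Product: 24 5-hydroxy-7-(methoxymethoxy)-3-[5-(methoxymethoxy)-2,2-dimethyl-2H-chromen-8-yl]-8-(3-methylbut-2-en-1-yl)-4H-chromen-4-one, via C6 dienone 23 (not isolated)
Conditions: Eu(fod)3 (10 mol %), NaHCO3, PhCl, 85 °C
Reagents that add atoms: none
Why: Lewis-acid-catalysed para-Claisen–Cope rearrangement in which Eu(fod)3 bound to the C4 carbonyl and O5 speeds the [3,3] shift to C6, giving dienone 23 (racemic, its single stereocentre is lost again), whose Cope [3,3] shift carries the chain to C8 with normal prenyl connectivity before enolisation restores ring A, as is established for 5-O-prenyl flavonoids and isoflavones.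

Step 15
Reactants: 24 5-hydroxy-7-(methoxymethoxy)-3-[5-(methoxymethoxy)-2,2-dimethyl-2H-chromen-8-yl]-8-(3-methylbut-2-en-1-yl)-4H-chromen-4-one
Product: 25 5,7-dihydroxy-3-(5-hydroxy-2,2-dimethyl-2H-chromen-8-yl)-8-(3-methylbut-2-en-1-yl)-4H-chromen-4-one
Conditions: HCl (methanolic), MeOH, 40 °C
Reagents that add atoms: none
Why: Acid-catalysed methanolysis of the two remaining phenolic MOM acetals under conditions that, by analogy with other ortho-prenylphenols and 2,2-dimethylchromenes, should be mild enough to avoid cyclisation of the prenyl group onto O7.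

**Compound list**

1 | phloroglucinol | Oc1cc(O)cc(O)c1 | starting material
2 | 3,5-bis(methoxymethoxy)phenol | COCOc1cc(O)cc(OCOC)c1 | intermediate
3 | 2-bromo-3,5-bis(methoxymethoxy)phenol | COCOc1cc(O)c(Br)c(OCOC)c1 | intermediate
4 | [2-bromo-3,5-bis(methoxymethoxy)phenoxy]trimethylsilane | COCOc1cc(O[Si](C)(C)C)c(Br)c(OCOC)c1 | intermediate
5 | lithium 3,5-bis(methoxymethoxy)-2-(trimethylsilyl)phenolate | COCOc1cc([O-])c([Si](C)(C)C)c(OCOC)c1.[Li+] | intermediate
6 | 3,5-bis(methoxymethoxy)-2-(trimethylsilyl)phenyl trifluoromethanesulfonate | COCOc1cc(OCOC)c([Si](C)(C)C)c(OS(=O)(=O)C(F)(F)F)c1 | intermediate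
7 | 2,4-dihydroxyphenylacetic acid | OC(=O)Cc1ccc(O)cc1O | starting material
8 | 6-hydroxybenzofuran-2(3H)-one | O=C1Cc2ccc(O)cc2O1 | intermediate
9 | 6-(methoxymethoxy)benzofuran-2(3H)-one | O=C1Cc2ccc(OCOC)cc2O1 | intermediate
10 | methyl 2-[2-hydroxy-4-(methoxymethoxy)phenyl]acetate | COC(=O)Cc1ccc(OCOC)cc1O | intermediate
11 | 3-chloro-3-methylbut-1-yne | C#CC(C)(C)Cl | starting material
12 | methyl 2-[4-(methoxymethoxy)-2-(2-methylbut-3-yn-2-yloxy)phenyl]acetate | COC(=O)Cc1ccc(OCOC)cc1OC(C)(C)C#C | intermediate
13 | methyl 2-[2-hydroxy-4-(methoxymethoxy)-3-(3-methylbuta-1,2-dien-1-yl)phenyl]acetate | COC(=O)Cc1ccc(OCOC)c(C=C=C(C)C)c1O | intermediate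
14 | methyl 2-[5-(methoxymethoxy)-2,2-dimethyl-2H-chromen-8-yl]acetate | COC(=O)Cc1ccc(OCOC)c2c1OC(C)(C)C=C2 | intermediate
15 | methyl formate | COC=O | starting material
16 | methyl (Z)-3-hydroxy-2-[5-(methoxymethoxy)-2,2-dimethyl-2H-chromen-8-yl]acrylate | O/C=C(\C(=O)OC)c1ccc(OCOC)c2c1OC(C)(C)C=C2 | intermediate
17 | 3,5-bis(methoxymethoxy)benzyne (1,2-didehydro-3,5-bis(methoxymethoxy)benzene) | C1#CC(OCOC)=CC(OCOC)=C1 | intermediate
18 | methyl (Z)-3-[2-caesio-3,5-bis(methoxymethoxy)phenoxy]-2-[5-(methoxymethoxy)-2,2-dimethyl-2H-chromen-8-yl]acrylate | COCOc1cc(OCOC)[c-]c(O/C=C(\C(=O)OC)c2ccc(OCOC)c3c2OC(C)(C)C=C3)c1.[Cs+] | intermediate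
19 | 5,7-bis(methoxymethoxy)-3-[5-(methoxymethoxy)-2,2-dimethyl-2H-chromen-8-yl]-4H-chromen-4-one | COCOc1cc(OCOC)c2c(=O)c(-c3ccc(OCOC)c4c3OC(C)(C)C=C4)coc2c1 | intermediate
20 | 5-hydroxy-7-(methoxymethoxy)-3-[5-(methoxymethoxy)-2,2-dimethyl-2H-chromen-8-yl]-4H-chromen-4-one | COCOc1cc(O)c2c(=O)c(-c3ccc(OCOC)c4c3OC(C)(C)C=C4)coc2c1 | intermediate
21 | prenyl bromide (1-bromo-3-methylbut-2-ene) | CC(C)=CCBr | starting material
22 | 7-(methoxymethoxy)-3-[5-(methoxymethoxy)-2,2-dimethyl-2H-chromen-8-yl]-5-(3-methylbut-2-en-1-yloxy)-4H-chromen-4-one | COCOc1cc(OCC=C(C)C)c2c(=O)c(-c3ccc(OCOC)c4c3OC(C)(C)C=C4)coc2c1 | intermediate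
23 | 7-(methoxymethoxy)-3-[5-(methoxymethoxy)-2,2-dimethyl-2H-chromen-8-yl]-6-(2-methylbut-3-en-2-yl)-4H-chromene-4,5(6H)-dione (racemic) | C=CC(C)(C)C1C(=O)C2=C(C=C1OCOC)OC=C(C2=O)c1ccc(OCOC)c2c1OC(C)(C)C=C2 | intermediate
24 | 5-hydroxy-7-(methoxymethoxy)-3-[5-(methoxymethoxy)-2,2-dimethyl-2H-chromen-8-yl]-8-(3-methylbut-2-en-1-yl)-4H-chromen-4-one | CC(C)=CCc1c(OCOC)cc(O)c2c(=O)c(-c3ccc(OCOC)c4c3OC(C)(C)C=C4)coc12 | intermediate
25 | 5,7-dihydroxy-3-(5-hydroxy-2,2-dimethyl-2H-chromen-8-yl)-8-(3-methylbut-2-en-1-yl)-4H-chromen-4-one | CC(C)=CCc1c(O)cc(O)c2c(=O)c(-c3ccc(O)c4c3OC(C)(C)C=C4)coc12 | target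

Total step count: 15.
Longest linear sequence: 11 steps (from 7 through steps 5–15 to 25). The aryne arm (steps 1–4) joins at step 11.

**Steps most likely to fail**

Step 11.
- Risk: the enolate may be arylated on carbon instead of oxygen. It may react through the rotamer in which oxygen and ester are trans. The aryl anion may also be protonated before it reaches the ester.
- Fallback: this is the deoxybenzoin route, known chemistry throughout, in which O1 arrives already bound to ring A. It sets out from 14 and 3 and comes back at 19. Ester 14 is treated with MeNHOMe·HCl and iPrMgCl in THF to give the Weinreb amide N-methoxy-N-methyl-2-[5-(methoxymethoxy)-2,2-dimethyl-2H-chromen-8-yl]acetamide F1. Bromophenol 3 with two equivalents of n-BuLi (THF, −78 °C) gives lithium 2-lithio-3,5-bis(methoxymethoxy)phenolate F2. This adds to F1 in a Weinreb ketone synthesis to give the deoxybenzoin 1-[2-hydroxy-4,6-bis(methoxymethoxy)phenyl]-2-[5-(methoxymethoxy)-2,2-dimethyl-2H-chromen-8-yl]ethan-1-one F3. Heating F3 with N,N-dimethylformamide dimethyl acetal in toluene supplies C2 as an enaminone, which closes onto the phenol with loss of dimethylamine and gives 19.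

Step 12.
- Risk: discrimination between the three acetals may be poor, so that the groups on O7 or O4′ start to leave before cleavage at O5 is complete.
- Fallback: the selection is moved from the cleavage to the protection. It sets out from 19 and comes back at 20. Methanolic HCl at 40 °C removes all three acetals to give the triol 5,7-dihydroxy-3-(5-hydroxy-2,2-dimethyl-2H-chromen-8-yl)-4H-chromen-4-one F4. MOMCl (2.2 equiv) with K2CO3 in acetone should then etherify only O7 and O4′, because the chelated 5-OH is by far the least reactive phenol. This gives 20.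

Step 14.
- Risk: the ortho dienone may enolise before the Cope shift, which would strand the chain on C6 in its reversed form. The allyl ether may also ionise with loss of the prenyl group.
- Fallback: the chain is delivered by an ortho-Claisen shift from O7 instead of a para shift from O5. It sets out from 19 and comes back at the target 25. Compound 19 is cleaved with methanolic HCl to the triol 5,7-dihydroxy-3-(5-hydroxy-2,2-dimethyl-2H-chromen-8-yl)-4H-chromen-4-one F4. Its most acidic phenol, 7-OH, is alkylated with 11 (K2CO3, 1 equiv, KI, DMF) to give 5-hydroxy-3-(5-hydroxy-2,2-dimethyl-2H-chromen-8-yl)-7-(2-methylbut-3-yn-2-yloxy)-4H-chromen-4-one F5. Semi-hydrogenation (H2, Pd/CaCO3 poisoned with Pb(OAc)2, quinoline, EtOAc) gives 5-hydroxy-3-(5-hydroxy-2,2-dimethyl-2H-chromen-8-yl)-7-(2-methylbut-3-en-2-yloxy)-4H-chromen-4-one F6. Heating F6 in xylenes at 130 °C should send the chain by a single [3,3] shift to C8, the ortho site favoured by the higher C7–C8 bond order of chromones. The shift inverts the allyl unit to the normal prenyl group, giving 25.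

**Further compounds**

F1 | step 11 | N-methoxy-N-methyl-2-[5-(methoxymethoxy)-2,2-dimethyl-2H-chromen-8-yl]acetamide | CON(C)C(=O)Cc1ccc(OCOC)c2c1OC(C)(C)C=C2
F2 | step 11 | lithium 2-lithio-3,5-bis(methoxymethoxy)phenolate | COCOc1cc([O-])c([Li])c(OCOC)c1.[Li+]
F3 | step 11 | 1-[2-hydroxy-4,6-bis(methoxymethoxy)phenyl]-2-[5-(methoxymethoxy)-2,2-dimethyl-2H-chromen-8-yl]ethan-1-one | COCOc1cc(O)c(C(=O)Cc2ccc(OCOC)c3c2OC(C)(C)C=C3)c(OCOC)c1
F4 | step 12 | 5,7-dihydroxy-3-(5-hydroxy-2,2-dimethyl-2H-chromen-8-yl)-4H-chromen-4-one | Oc1cc(O)c2c(=O)c(-c3ccc(O)c4c3OC(C)(C)C=C4)coc2c1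
F5 | step 14 | 5-hydroxy-3-(5-hydroxy-2,2-dimethyl-2H-chromen-8-yl)-7-(2-methylbut-3-yn-2-yloxy)-4H-chromen-4-one | C#CC(C)(C)Oc1cc(O)c2c(=O)c(-c3ccc(O)c4c3OC(C)(C)C=C4)coc2c1
F6 | step 14 | 5-hydroxy-3-(5-hydroxy-2,2-dimethyl-2H-chromen-8-yl)-7-(2-methylbut-3-en-2-yloxy)-4H-chromen-4-one | C=CC(C)(C)Oc1cc(O)c2c(=O)c(-c3ccc(O)c4c3OC(C)(C)C=C4)coc2c1
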